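The data are calculated for an exercise; the scatter is artificial.

Count the half-lives of D up to the reading: the length asked for is monomer in chains over chains begun, and the runs show the first of these but not the second.

| setting | theta | alpha | flask |
|---|---|---|---|
| E | 0.10 M (fed, over 1.0 min) | 0.10 M (fed, over 1.0 min) | 0.10 M (fed, over 1.0 min) |
| Q | 1 mM | 0.67 mM | 1.00 mM |
| D | 10 mM | 10 mM | 10 mM |
| remark | the very flask that is asked about, followed so far; the fed solution adds 0.50 times the starting volume | run made earlier; the fed solution adds 0.50 times the starting volume | the fed solution adds 0.50 times the starting volume |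
| time |  |  | 10 min |

theta run (percent of the E charged)

| time / s | G / % | E / % |
|---|---|---|
| 10.0 | 1.2 | 15.6 |
| 20.0 | 2.7 | 28.8 |
| 40.0 | 10.1 | 53.2 |
| 60.0 | 18.6 | 75.9 |
| 80.0 | 20.1 | 71.4 |
| 120 | 22.4 | 68.0 |

alpha run (percent of the E charged)

| time / min | G / % | E / % |
|---|---|---|
| 0.833 | 12.7 | 62.7 |
| 1.33 | 20.4 | 71.8 |
| 2.00 | 23.5 | 69.5 |
| 4.00 | 24.1 | 69.0 |
| 6.00 | 23.5 | 67.5 |
| 10.0 | 21.0 | 67.6 |

(readings scatter by 1 percentage point)

- charges are per starting volume, the dose included; the dosed solution carries all of it
- the average divides the monomer in chains by the number of chains begun, living and dead together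
- the earlier runs do not show the number of chains; that part of a forecast is a guess
- percentages count the whole charge, also what has not yet gone in

1. whether the average number of monomer units in a chain (chains begun, living or dead) reaches 9.0 by 10 min (yes / no)
2. average number of monomer units in a chain (chains begun, living or dead) at 10 min

In the first instants of theta, E trickles in among the D, and your working assumption is that a chain begins when E meets D, at a rate proportional to cE and cD. By 20.0 s, G reads 2.7% and E, climbing from nothing, reads 28.8%, so mean cE is about half that reading. Counting that G as chain starts gives each D a use rate of 0.0135 s⁻¹, a reading with 1 percentage point of scatter on a small number.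

Later in theta, the feed stops at 1.0 min, and by 120 s E reads 68.0% in the enlarged volume, so cE is 45.3 mM. That exceeds the diluted charge of D, 6.67 mM, so treat D's loss as pseudo-first-order. Scaling the use rate by this cE over the early mean gives 0.272 min, the D half-life.

At the end of theta, G moves from 20.1% to 22.4% between 80.0 s and 120 s while E still reads 68.0%, so E has not run out. From the end of the feed to 10 min lie 33.1 half-lives, so your reckoning counts the whole 10 mM of D as chains begun. With G at its last reading, the length is 2.24, below 9.0.

The forecast, which agrees with this on the yes-or-no but differs on the length, gave no and 6, on the words “I guess about 3–4 mM of chains”.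

The flask gives no and 2.21 units per chain at 10 min, with G at 22.1%. D stands at 10.6% at 1.00 min and 0% at 5.00 min. Between those two times, 0.272 min counts 14.7 half-lives, which takes that remainder to hardly any of the charge.

    L + Q → J (k = 17.8 M⁻¹ s⁻¹)
    E + L → G + L, rate k2*[L]*[E] (k = 2.11 M⁻¹ s⁻¹)
    L + E → X (k = 1.59 M⁻¹ s⁻¹)
    E + D → L + G (k = 1.23 M⁻¹ s⁻¹)

Take the neighbour flask with 0.040 M of E, all else as in theta. That flask ends with E at 23.1% of its own charge, so cE there is 6.15 mM, and 0.272 min scaled by 45.3 mM over this cE gives 2.00 min, or 4.49 half-lives after the feed if cE stood at that closing value throughout. The computed neighbour flask holds D at 0.181% at 10.0 min, which is 9.11 halvings of its charge counted from the start, with 54.6% of its E as G and 2.19 units per chain.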